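## The problem

The target is the O7 ether of isofraxidin with C11 of a bicyclic sesquiterpene: a trans-fused decalin that carries a C7=C8 double bond and an acetoxy group on C3. Drimane numbering is used throughout: ring A is C1–C5 and C10, ring B is C5–C10, C11 is the oxymethylene on C9, C12 the methyl on C8, C13 and C14 the methyls on C4, and C15 the methyl on C10. Four stereocentres have to be set (C3, C5, C9, C10); three are contiguous around ring B and C10 is quaternary. H5 is trans to C15 and C11 is trans to C15, that is, cis to C1; C9 cannot be epimerised in the target, so this relation must be right in the step that creates it. C3 is remote, but once the trans-decalin exists ring A is a locked chair, so the equatorial (β) oxygen at C3 can be left to substrate control. The coumarin is a lactone and a Michael and radical acceptor, the acetate is base-labile, and the trisubstituted C7=C8 alkene can migrate under acid or be reduced; arene and acetate therefore come last, and the alkene must be carried through. The C11–O bond sits on a β-branched primary carbon next to the quaternary centre, so forming it by displacement is not trivial. The enabling feature is that C11–O and C1 are cis on the neighbouring ring B atoms C9 and C10: an O–C1 ester can tie a C6–C9 diene to a C5=C10 dienophile, a [4+2] closure forms C5–C6 and C9–C10, C7=C8 is the alkene left behind, and the trans relation of C1 and C4 is the geometry of an E dienophile.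

## Retrosynthesis

**C3–O acyl and C11–O aryl bonds.** Target 22 is cut at the acetate to alcohol 21, and 21 at the C11–O7 ether to diol 19 and isofraxidin 20. The ether is cut late because the coumarin would not survive the thiolate, cuprate, hydride, ylide and radical steps of the terpene synthesis, and because 20 can be bought whole. Etherifying before acetylating lets the primary C11 hydroxyl and the hindered secondary C3 hydroxyl of 19 be told apart by reactivity alone, so no protecting group is needed. The forward reaction must displace at a β-branched CH2 with a di-ortho-substituted phenol.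

**C3–C4.** Diol 19 is opened to hydroxy aldehyde 18, which has only ring B, an isopropenyl group on C5 and a three-carbon aldehyde chain on C10. This one cut removes ring A, the quaternary C4 and the C3 stereocentre. A polar closure between the same groups (Prins or ene) would bond C3 to the terminal CH2 and give a seven-membered ring; only a tertiary C4 radical bonds C3 to C4. The forward step needs hydrogen-atom transfer to the isopropenyl group in preference to C7=C8, 6-exo addition to the aldehyde, and the equatorial alcohol.

**C2–C3, C1–C2 and the C1 oxidation level.** Aldehyde 18 comes from vinyl alcohol 17 by hydroformylation (adds C3), 17 from lactol 16 by methylenation (adds C2 and frees the C11 hydroxyl), and 16 from lactone 15 by partial reduction. This turns the lactone carbonyl C1 into a CH2 bearing two more carbons in three steps. A two-carbon stabilised ylide on the lactol would need a conjugate reduction and an ester reduction and would invite oxa-Michael closure by the C11 hydroxyl, so it is kept as a reserve. The forward hydroformylation must select the monosubstituted alkene.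

**C4 substituents.** Isopropenyl lactone 15 is traced through methyl ketone 14 and thioester 13 to imide 12. Each step touches only the C4 carbonyl in the presence of the lactone, the auxiliary is recovered, and the methylenation is non-basic so C5, α to the ketone, keeps its configuration.

**C5–C6 and C9–C10 (key step).** Lactone imide 12 is the intramolecular Diels–Alder adduct of triene imide 11. Against a polyene cyclisation or an intermolecular cycloaddition, this cut fixes all three ring B stereocentres by geometry (Z diene, short tether, E dienophile) and leaves only the facial sense to the auxiliary. Precursor 11 is acyclic with one stereocentre, that of the auxiliary.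

**C4–N and C5=C10.** Imide 11 is cut at the imide C–N bond to acid 8 and oxazolidinone 9, and 8 at the C5=C10 double bond to ylide 6 and glyoxylic acid 7. A Wittig reaction of an α-branched stabilised ylide with an aldehyde gives the E trisubstituted alkene reliably. It also leaves C4 as the free acid and C1 as the dienyl ester by construction, which differentiating the two carboxyls of a preformed C5 diacid would not guarantee.

**The diene ester.** Ylide 6 comes from bromo ester 4, 4 from dienol 2 and acid bromide 3, and 2 from commercial enynol 1 by semihydrogenation. The Z geometry of 1 is the only stereochemical information the diene needs.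

## Roads not taken

**Alternative 1:** squarate benzannulation. The cut is C4a–C8a of the arene. Cyclobutenone A1, made from a squaric ester, the C3-silylated terpene alcohol and an alkenyllithium, would be heated to about 140 °C. Ring opening gives a dienyl ketene, six-electron closure and tautomerisation give phenol A2, and acetal hydrolysis and olefination–lactonisation would then build the pyranone.
- Merit: the C11–O bond is formed by addition–elimination of the terpene alkoxide at an sp2 squarate carbon, which is far less sensitive to hindrance at C11 than any displacement. In this respect it is better than the chosen plan, whose Mitsunobu step is a real risk.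
- Weak points: it builds the one part that can be bought (20). It still needs the complete terpene alcohol, so it solves none of the four stereocentres. The alkenyl addition must distinguish two nearly equal vinylogous ester carbonyls. About six further steps follow the benzannulation.
- Comparison: the chosen plan accepts the hindered etherification and keeps a sulfonate displacement in reserve for it.

**Alternative 2:** biomimetic epoxy-polyene bicyclisation. The cut is C4–C5 and C9–C10. Epoxide A3, the (2Z,6E)-farnesyl ether of 20 with an (S)-10,11-epoxide, would be opened by an alkylaluminium dichloride. The two trisubstituted alkenes add in turn and loss of the C7 proton gives alcohol A4, which is identical with 21.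
- Merit: it is much shorter, about six steps from a commercial sesquiterpene alcohol, and it makes both rings and all four stereocentres in one step. On step count it is clearly better than the chosen plan.
- Weak points: the allylic oxygen deactivates the C2=C3 alkene towards the second closure. The (2Z)-allylic aryl ether has a good phenoxide leaving group and can ionise under the Lewis acid, which would scramble the Z geometry that encodes C9. The chair–chair fold must place CH2OAr axial. The final proton loss can give C7=C8, C8=C9 or exocyclic alkenes. Monocyclic products and coumarin–Lewis acid complexation are expected to cut into the yield.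
- Comparison: the chosen plan has some nine more steps. It offers in return a C9 configuration and alkene position fixed by the geometry of a concerted cycloaddition, and no Lewis acid ever acting on an aryl allyl ether.

**Alternative 3:** quinone Diels–Alder. The cut is C1–C10 and C4–C5. Quinone A5 and siloxy diene A6 would combine under a chiral oxazaborolidinium acid to give cis-fused ene-dione A7.
- Merit: it is convergent and catalytic in chirality, and delivers C10, the gem-dimethyl C4 and the C3 oxygen together. It reaches a bicyclic core faster than the chosen plan.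
- Weak points: A6 must bond through its gem-dimethyl terminus, a poor diene end. A7 is cis-fused, so C5 must be epimerised through the C6 ketone. The C6 oxygen must be removed. C11 is absent and must be added at the C9 ketone, where addition to a C9 exocyclic alkene from the face away from C15 would be expected to place C11 cis to C15, the wrong epimer.
- Comparison: the chosen plan is longer to the bicycle but sets C9, the trans fusion and the C7=C8 alkene directly, with no deoxygenation or epimerisation.

Key step: step 6

Remark: metal-bound forms of a numbered compound (the aluminium chelate of 11, metal alkoxides before work-up) are treated as states of that compound and are not numbered separately. "β" means the face of the ring system that carries C15.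

## Route

Step 1
Reactants: 1 (2Z)-3-methylpent-2-en-4-yn-1-ol
Product: 2 (2Z)-3-methylpenta-2,4-dien-1-ol
Conditions: H2 (1 atm, one equivalent), Pd/CaCO3 poisoned with Pb(OAc)2, quinoline, Et2O, 0 °C → rt
Reagents that add atoms: none
Why: Semihydrogenation of a terminal alkyne on poisoned palladium (Lindlar reduction) stops at the vinyl group; the existing Z trisubstituted alkene is untouched, so the geometry that later forces the cis lactone is carried over.

Step 2
Reactants: 2 (2Z)-3-methylpenta-2,4-dien-1-ol; 3 2-bromopropanoyl bromide (racemic)
Product: 4 (2Z)-3-methylpenta-2,4-dien-1-yl 2-bromopropanoate (racemic at the bromine-bearing carbon)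
Conditions: pyridine, CH2Cl2, −20 → 0 °C
Reagents that add atoms: none
Why: O-Acylation of a primary allylic alcohol by an acid bromide with pyridine as acid scavenger; the low temperature keeps the pentadienyl alcohol from ionising and the α-bromide from being displaced by pyridine.

Step 3
Reactants: 4 (2Z)-3-methylpenta-2,4-dien-1-yl 2-bromopropanoate
Product: 6 (2Z)-3-methylpenta-2,4-dien-1-yl 2-(triphenyl-λ5-phosphanylidene)propanoate, via phosphonium bromide 5 (not isolated)
Conditions: PPh3, toluene, 60 °C; then aq. NaOH, CH2Cl2, 0 °C
Reagents that add atoms: triphenylphosphine, c1ccc(cc1)P(c1ccccc1)c1ccccc1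
Why: SN2 quaternisation of the phosphine by the α-bromo ester and deprotonation of the acidic α-CH give the ester-stabilised ylide (Wittig reagent synthesis); the brief cold two-phase base treatment should leave the dienyl ester intact.

Step 4
Reactants: 6 (2Z)-3-methylpenta-2,4-dien-1-yl 2-(triphenyl-λ5-phosphanylidene)propanoate; 7 glyoxylic acid monohydrate
Product: 8 (2E)-3-methyl-4-{[(2Z)-3-methylpenta-2,4-dien-1-yl]oxy}-4-oxobut-2-enoic acid
Conditions: CH2Cl2, 0 °C → rt; bicarbonate extraction, then acidification
Reagents that add atoms: none
Why: Wittig reaction of an α-branched stabilised ylide with an aldehyde gives the trisubstituted alkene with the ester trans to the aldehyde-derived carbon, which is the E (mesaconate) geometry; C4 emerges as the free acid and C1 as the dienyl ester, so the two carboxyls are differentiated by construction.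

Step 5
Reactants: 8 (2E)-3-methyl-4-{[(2Z)-3-methylpenta-2,4-dien-1-yl]oxy}-4-oxobut-2-enoic acid; 9 (4R)-4-benzyl-1,3-oxazolidin-2-one
Product: 11 (4R)-4-benzyl-3-{(2E)-3-methyl-4-[(2Z)-3-methylpenta-2,4-dien-1-yloxy]-4-oxobut-2-enoyl}-1,3-oxazolidin-2-one, via mixed pivalic anhydride 10 (not isolated)
Conditions: t-BuCOCl, Et3N, THF, −20 °C; then 9, LiCl, −20 °C → rt
Reagents that add atoms: none
Why: Mixed-anhydride N-acylation of the oxazolidinone under LiCl/Et3N conditions; attack goes to the unhindered enoyl carbonyl of the anhydride, and the mild base should avoid conjugate addition to the fumarate-type acceptor and isomerisation of either alkene.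

Step 6
Reactants: 11 (4R)-4-benzyl-3-{(2E)-3-methyl-4-[(2Z)-3-methylpenta-2,4-dien-1-yloxy]-4-oxobut-2-enoyl}-1,3-oxazolidin-2-one
Product: 12 (4R)-4-benzyl-3-{[(3aR,7R,7aR)-4,7a-dimethyl-1-oxo-1,3,3a,6,7,7a-hexahydro-2-benzofuran-7-yl]carbonyl}-1,3-oxazolidin-2-one (cis-fused lactone; imide carbonyl C4 trans to lactone carbonyl C1 and cis to C15)
Conditions: Et2AlCl (1.5 equiv), CH2Cl2, −78 → −20 °C; aq. HCl quench
Reagents that add atoms: none
Why: This is an intramolecular Diels–Alder reaction of an ester-tethered 1,3,8-nonatriene bearing an N-enoyl oxazolidinone, the known Lewis-acid-promoted, auxiliary-controlled class. Et2AlCl binds the imide and ring carbonyls as a six-membered cationic chelate, which lowers the dienophile LUMO, holds the enoyl s-cis (C5 carries only H, so nothing clashes with the auxiliary) and makes C10 the electrophilic end, matched to C9, the diene terminus with the largest HOMO coefficient; C9–C10 should lead in an asynchronous concerted [4+2] and C5–C6 follow. Ring B closes as the six-membered cycloadduct ring, suprafacial on both partners, and the γ-lactone closes as the five-membered ring spanned by the three-atom C11–O–C1 tether when C9–C10 forms (type-one IMDA), which for a Z diene can only be cis-fused. C9 relative to C10 is therefore fixed by the Z diene and the short tether (C11 cis to C1, trans to C15), C5 relative to C10 by the E dienophile (C4 trans to C1, the later trans ring fusion), and the absolute sense at C5 and C10 by the (R)-benzyl group, which covers one face of the chelated enoyl so that the diene adds to the C5 re face. In this forced geometry the chelated imide carbonyl lies endo and the tether carbonyl exo, so no endo/exo question arises; the only selectivity the step must deliver is π-facial, and the auxiliary supplies it. The ester has to rotate out of its preferred conformation for the tether to reach, the usual handicap of ester tethers, which is why the dienophile is given chelate activation. The cycloaddition must also outrun ionisation of the pentadienyl ester; the bidentate imide should hold the aluminium away from the ester oxygen, and the low temperature excludes the 1,5-hydrogen shift open to Z dienes.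

Step 7
Reactants: 12 lactone imide
Product: 13 S-ethyl (3aR,7R,7aR)-4,7a-dimethyl-1-oxo-1,3,3a,6,7,7a-hexahydro-2-benzofuran-7-carbothioate
Conditions: EtSH, n-BuLi, THF, 0 °C; aq. NH4Cl
Reagents that add atoms: ethanethiol, CCS
Why: Lithium ethanethiolate attacks the exocyclic imide carbonyl selectively even in hindered N-acyl oxazolidinones (thiolysis to the thioester) and releases the auxiliary for recovery; the weakly basic thiolate at 0 °C should neither epimerise C5 nor open the α-quaternary lactone.

Step 8
Reactants: 13 thioester
Product: 14 (3aR,7R,7aR)-7-acetyl-4,7a-dimethyl-3a,6,7,7a-tetrahydro-2-benzofuran-1(3H)-one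
Conditions: Me2CuLi (from CuI and MeLi), Et2O, −78 → −40 °C; aq. NH4Cl
Reagents that add atoms: methyllithium, [Li]C
Why: Acyl substitution of a thioester by a lithium dialkylcuprate stops at the ketone; lactones are inert to the cuprate at low temperature, so only C4 reacts and C5 is not enolised.

Step 9
Reactants: 14 methyl ketone
Product: 15 (3aR,7S,7aS)-4,7a-dimethyl-7-(prop-1-en-2-yl)-3a,6,7,7a-tetrahydro-2-benzofuran-1(3H)-one (same spatial arrangement as 14; descriptors change with priorities only)
Conditions: Zn, CH2Br2, TiCl4, THF/CH2Cl2, 0 °C → rt
Reagents that add atoms: dibromomethane, BrCBr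
Why: Takai–Lombardo methylenation converts ketones into 1,1-disubstituted alkenes under non-basic conditions, so the C5 stereocentre α to the ketone should not epimerise, and the reagent does not attack lactones.

Step 10
Reactants: 15 isopropenyl lactone
Product: 16 (3aR,7S,7aS)-4,7a-dimethyl-7-(prop-1-en-2-yl)-1,3,3a,6,7,7a-hexahydro-2-benzofuran-1-ol (lactol, mixture at C1)
Conditions: i-Bu2AlH, CH2Cl2, −78 °C; aq. potassium sodium tartrate
Reagents that add atoms: none
Why: Partial reduction of a γ-lactone by a dialkylaluminium hydride at −78 °C stops at the aluminium hemiacetal and gives the lactol; the α-quaternary centre slows over-reduction further.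

Step 11
Reactants: 16 lactol
Product: 17 [(1R,5S,6S)-6-ethenyl-2,6-dimethyl-5-(prop-1-en-2-yl)cyclohex-2-en-1-yl]methanol (hydroxymethyl cis to vinyl, trans to C15 and to isopropenyl)
Conditions: Ph3PCH3Br, KOt-Bu, THF, 0 → 50 °C
Reagents that add atoms: methyltriphenylphosphonium bromide, C[P+](c1ccccc1)(c1ccccc1)c1ccccc1.[Br-]
Why: Wittig methylenation of a lactol through its open hydroxy-aldehyde form; the aldehyde carbon C1 has no α-hydrogen, so nothing can epimerise, and the step frees the C11 hydroxyl while adding C2.

Step 12
Reactants: 17 vinyl alcohol
Product: 18 3-[(1S,2R,6S)-2-(hydroxymethyl)-1,3-dimethyl-6-(prop-1-en-2-yl)cyclohex-3-en-1-yl]propanal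
Conditions: CO/H2 (1:1, 10 bar), Rh(acac)(CO)2 (2 mol %), BIPHEPHOS, toluene, 60 °C
Reagents that add atoms: carbon monoxide, [C-]#[O+]
Why: Rhodium/bisphosphite-catalysed hydroformylation puts the formyl group on the terminal carbon of a monosubstituted alkene; the vinyl group on quaternary C10 cannot give a branched aldehyde and has no allylic hydrogen to isomerise, while 1,1-disubstituted and trisubstituted alkenes react much more slowly under these conditions.

Step 13
Reactants: 18 hydroxy aldehyde
Product: 19 (1R,4aR,6S,8aS)-1-(hydroxymethyl)-2,5,5,8a-tetramethyl-1,4,4a,5,6,7,8,8a-octahydronaphthalen-6-ol (3β-hydroxy, 5α-H, C11 α, C15 β)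
Conditions: Fe(acac)3 (30 mol %), PhSiH3, EtOH, 60 °C
Reagents that add atoms: none
Why: Iron-hydride Markovnikov hydrogen-atom transfer to the 1,1-disubstituted alkene gives the tertiary C4 radical, which adds 6-exo to the aldehyde carbon C3; the alkoxy radical is then reduced and protonated (HAT-initiated reductive alkene–carbonyl radical cyclisation). Ring A forms as a chair trans-fused to ring B with the C3 oxygen equatorial, away from the axial hydrogens on C1 and C5, which should give the 3β-alcohol; the trisubstituted C7=C8 alkene is a slower hydrogen-atom acceptor than the isopropenyl group.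

Step 14
Reactants: 19 diol; 20 isofraxidin (7-hydroxy-6,8-dimethoxy-2H-chromen-2-one)
Product: 21 7-{[(1R,4aR,6S,8aS)-6-hydroxy-2,5,5,8a-tetramethyl-1,4,4a,5,6,7,8,8a-octahydronaphthalen-1-yl]methoxy}-6,8-dimethoxy-2H-chromen-2-one
Conditions: PPh3, DIAD, THF, 0 °C → rt
Reagents that add atoms: none
Why: Mitsunobu etherification: the alkoxyphosphonium ion forms at the primary C11 hydroxyl and is displaced by the acidic phenoxide of 20 at a CH2 carbon, so no stereocentre is involved; the secondary C3 hydroxyl beside the gem-dimethyl carbon is too hindered to be activated, which gives site selectivity without protection.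

Step 15
Reactants: 21 3β-alcohol
Product: 22 7-{[(1R,4aR,6S,8aS)-6-acetoxy-2,5,5,8a-tetramethyl-1,4,4a,5,6,7,8,8a-octahydronaphthalen-1-yl]methoxy}-6,8-dimethoxy-2H-chromen-2-one (CNP0285931.2)
Conditions: Ac2O, DMAP (cat.), pyridine, rt
Reagents that add atoms: acetic anhydride, CC(=O)OC(C)=O
Why: DMAP-catalysed acylation of the hindered equatorial alcohol proceeds with retention at C3; the coumarin lactone and the aryl ethers are inert to acetic anhydride in pyridine.

## Compound list

1 | (2Z)-3-methylpent-2-en-4-yn-1-ol | C#C/C(C)=C\CO | starting material
2 | (2Z)-3-methylpenta-2,4-dien-1-ol | C=C/C(C)=C\CO | intermediate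
3 | 2-bromopropanoyl bromide (racemic) | CC(Br)C(Br)=O | starting material
4 | (2Z)-3-methylpenta-2,4-dien-1-yl 2-bromopropanoate (racemic) | C=C/C(C)=C\COC(=O)C(C)Br | intermediate
5 | {1-[(2Z)-3-methylpenta-2,4-dien-1-yloxy]-1-oxopropan-2-yl}triphenylphosphonium bromide | C=C/C(C)=C\COC(=O)C(C)[P+](c1ccccc1)(c1ccccc1)c1ccccc1.[Br-] | intermediate (not isolated)
6 | (2Z)-3-methylpenta-2,4-dien-1-yl 2-(triphenyl-λ5-phosphanylidene)propanoate | C=C/C(C)=C\COC(=O)C(C)=P(c1ccccc1)(c1ccccc1)c1ccccc1 | intermediate
7 | glyoxylic acid monohydrate | OC(O)C(=O)O | starting material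
8 | (2E)-3-methyl-4-{[(2Z)-3-methylpenta-2,4-dien-1-yl]oxy}-4-oxobut-2-enoic acid | C=C/C(C)=C\COC(=O)/C(C)=C/C(=O)O | intermediate
9 | (4R)-4-benzyl-1,3-oxazolidin-2-one | O=C1N[C@H](Cc2ccccc2)CO1 | starting material
10 | mixed anhydride of 8 with pivalic acid | C=C/C(C)=C\COC(=O)/C(C)=C/C(=O)OC(=O)C(C)(C)C | intermediate (not isolated)
11 | (4R)-4-benzyl-3-{(2E)-3-methyl-4-[(2Z)-3-methylpenta-2,4-dien-1-yloxy]-4-oxobut-2-enoyl}-1,3-oxazolidin-2-one | C=C/C(C)=C\COC(=O)/C(C)=C/C(=O)N1[C@H](Cc2ccccc2)COC1=O | intermediate
12 | (4R)-4-benzyl-3-{[(3aR,7R,7aR)-4,7a-dimethyl-1-oxo-1,3,3a,6,7,7a-hexahydro-2-benzofuran-7-yl]carbonyl}-1,3-oxazolidin-2-one | O=C1OC[C@@H]2C(C)=CC[C@@H](C(=O)N3[C@H](Cc4ccccc4)COC3=O)[C@]12C | intermediate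
13 | S-ethyl (3aR,7R,7aR)-4,7a-dimethyl-1-oxo-1,3,3a,6,7,7a-hexahydro-2-benzofuran-7-carbothioate | O=C1OC[C@@H]2C(C)=CC[C@@H](C(=O)SCC)[C@]12C | intermediate
14 | (3aR,7R,7aR)-7-acetyl-4,7a-dimethyl-3a,6,7,7a-tetrahydro-2-benzofuran-1(3H)-one | O=C1OC[C@@H]2C(C)=CC[C@@H](C(C)=O)[C@]12C | intermediate
15 | (3aR,7S,7aS)-4,7a-dimethyl-7-(prop-1-en-2-yl)-3a,6,7,7a-tetrahydro-2-benzofuran-1(3H)-one | O=C1OC[C@@H]2C(C)=CC[C@@H](C(C)=C)[C@]12C | intermediate
16 | (3aR,7S,7aS)-4,7a-dimethyl-7-(prop-1-en-2-yl)-1,3,3a,6,7,7a-hexahydro-2-benzofuran-1-ol (mixture at C1) | OC1OC[C@@H]2C(C)=CC[C@@H](C(C)=C)[C@]12C | intermediate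
17 | [(1R,5S,6S)-6-ethenyl-2,6-dimethyl-5-(prop-1-en-2-yl)cyclohex-2-en-1-yl]methanol | OC[C@@H]1C(C)=CC[C@@H](C(C)=C)[C@]1(C)C=C | intermediate
18 | 3-[(1S,2R,6S)-2-(hydroxymethyl)-1,3-dimethyl-6-(prop-1-en-2-yl)cyclohex-3-en-1-yl]propanal | OC[C@@H]1C(C)=CC[C@@H](C(C)=C)[C@]1(C)CCC=O | intermediate
19 | (1R,4aR,6S,8aS)-1-(hydroxymethyl)-2,5,5,8a-tetramethyl-1,4,4a,5,6,7,8,8a-octahydronaphthalen-6-ol | OC[C@@H]1C(C)=CC[C@H]2C(C)(C)[C@@H](O)CC[C@]12C | intermediate
20 | isofraxidin (7-hydroxy-6,8-dimethoxy-2H-chromen-2-one) | COc1cc2ccc(=O)oc2c(OC)c1O | starting material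
21 | 7-{[(1R,4aR,6S,8aS)-6-hydroxy-2,5,5,8a-tetramethyl-1,4,4a,5,6,7,8,8a-octahydronaphthalen-1-yl]methoxy}-6,8-dimethoxy-2H-chromen-2-one | COc1cc2ccc(=O)oc2c(OC)c1OC[C@@H]1C(C)=CC[C@H]2C(C)(C)[C@@H](O)CC[C@]12C | intermediate
22 | 7-{[(1R,4aR,6S,8aS)-6-acetoxy-2,5,5,8a-tetramethyl-1,4,4a,5,6,7,8,8a-octahydronaphthalen-1-yl]methoxy}-6,8-dimethoxy-2H-chromen-2-one | COc1cc2ccc(=O)oc2c(OC)c1OC[C@@H]1C(C)=CC[C@H]2C(C)(C)[C@@H](OC(C)=O)CC[C@]12C | target

## Step count and least certain steps

Total: 15 steps. Longest linear sequence: 15 steps (1 → 22); compounds 3, 7, 9 and 20 enter as purchased materials. No protecting group is used.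

**Step 6 (key step).** The cycloaddition may be too slow at temperatures where the aluminium chelate is well behaved: the ester must leave its preferred conformation, the diene is Z, and C10 becomes quaternary. Ionisation of the pentadienyl C11–O bond by the Lewis acid, or diene oligomerisation, could then overtake ring closure. Facial discrimination may also erode, because the methyl on C10 lies cis to the imide carbonyl and can twist the chelated enoyl out of plane. The fallback replaces auxiliary control by catalyst control with a milder cationic Lewis acid. It sets out from acid 8: its mixed anhydride 10 is intercepted by 1,3-oxazolidin-2-one (LiCl, Et3N) to give 3-{(2E)-3-methyl-4-[(2Z)-3-methylpenta-2,4-dien-1-yloxy]-4-oxobut-2-enoyl}-1,3-oxazolidin-2-one F1. Cyclisation of F1 with the divalent copper complex [Cu((S,S)-t-Bu-box)](SbF6)2 in CH2Cl2 follows; its square-planar chelate is expected to expose the same C5 face as the (R)-benzyl auxiliary. This should give 3-{[(3aR,7R,7aR)-4,7a-dimethyl-1-oxo-1,3,3a,6,7,7a-hexahydro-2-benzofuran-7-yl]carbonyl}-1,3-oxazolidin-2-one F2. Thiolysis with EtSH/n-BuLi returns to the route at thioester 13.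

**Step 13.** Hydrogen-atom transfer may also reach the C7=C8 alkene; the tertiary radical may be reduced before it adds, since addition to a carbonyl is reversible; the aldehyde may be reduced by the silane; and axial attack may compete, eroding the C3 configuration. The fallback makes the C–C bond formation irreversible and sets C3 in a separate hydride reduction. It sets out from 18: condensation with hydroxylamine gives the oxime of 18 F3, and Cu(OAc)2-catalysed dehydration in MeCN gives 3-[(1S,2R,6S)-2-(hydroxymethyl)-1,3-dimethyl-6-(prop-1-en-2-yl)cyclohex-3-en-1-yl]propanenitrile F4. The known HAT-initiated cyclisation of alkenyl nitriles (Fe(acac)3, PhSiH3, EtOH; hydrolytic work-up) gives the 3-ketone corresponding to 19 F5. NaBH4 reduction of this 4,4-dimethyl-3-ketone delivers hydride to the axial position and should give the equatorial alcohol, returning to the route at diol 19.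

**Step 14.** Displacement at C11 may stall at the alkoxyphosphonium stage, because the approach is screened by the quaternary C10 on one side and by the two ortho methoxy groups of the phenoxide on the other; the azodicarboxylate-derived anion then consumes the activated alcohol. The fallback separates activation from displacement. It sets out from diol 19: Tf2O with 2,6-di-tert-butylpyridine at −78 °C, selective for the primary hydroxyl, gives the C11 trifluoromethanesulfonate of 19 F6. F6 is displaced by the caesium phenoxide of 20 (Cs2CO3, DMF, 0 °C → rt), returning to the route at 21.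

**Step 12.** Slow turnover at the neopentyl-type vinyl group may let the rhodium hydride reach the isopropenyl group (hydroformylation or isomerisation there) or hydrogenate the vinyl group. The fallback adds C2 and C3 together by olefination and avoids 17. It sets out from lactol 16: Wittig reaction with Ph3P=CHCO2Me in toluene, kept neutral to avoid oxa-Michael closure, gives methyl (2E)-3-[(1S,2R,6S)-2-(hydroxymethyl)-1,3-dimethyl-6-(prop-1-en-2-yl)cyclohex-3-en-1-yl]prop-2-enoate F7. Conjugate reduction with [(Ph3P)CuH]6, which leaves isolated alkenes alone, gives methyl 3-[(1S,2R,6S)-2-(hydroxymethyl)-1,3-dimethyl-6-(prop-1-en-2-yl)cyclohex-3-en-1-yl]propanoate F8. i-Bu2AlH at −78 °C returns to the route at aldehyde 18.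

## Further compounds

F1 | step 6 | 3-{(2E)-3-methyl-4-[(2Z)-3-methylpenta-2,4-dien-1-yloxy]-4-oxobut-2-enoyl}-1,3-oxazolidin-2-one | C=C/C(C)=C\COC(=O)/C(C)=C/C(=O)N1CCOC1=O
F2 | step 6 | 3-{[(3aR,7R,7aR)-4,7a-dimethyl-1-oxo-1,3,3a,6,7,7a-hexahydro-2-benzofuran-7-yl]carbonyl}-1,3-oxazolidin-2-one | O=C1OC[C@@H]2C(C)=CC[C@@H](C(=O)N3CCOC3=O)[C@]12C
F3 | step 13 | oxime of 18 | OC[C@@H]1C(C)=CC[C@@H](C(C)=C)[C@]1(C)CCC=NO
F4 | step 13 | 3-[(1S,2R,6S)-2-(hydroxymethyl)-1,3-dimethyl-6-(prop-1-en-2-yl)cyclohex-3-en-1-yl]propanenitrile | OC[C@@H]1C(C)=CC[C@@H](C(C)=C)[C@]1(C)CCC#N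
F5 | step 13 | 3-ketone corresponding to 19 | OC[C@@H]1C(C)=CC[C@H]2C(C)(C)C(=O)CC[C@]12C
F6 | step 14 | C11 trifluoromethanesulfonate of 19 | O=S(=O)(OC[C@@H]1C(C)=CC[C@H]2C(C)(C)[C@@H](O)CC[C@]12C)C(F)(F)F
F7 | step 12 | methyl (2E)-3-[(1S,2R,6S)-2-(hydroxymethyl)-1,3-dimethyl-6-(prop-1-en-2-yl)cyclohex-3-en-1-yl]prop-2-enoate | OC[C@@H]1C(C)=CC[C@@H](C(C)=C)[C@]1(C)/C=C/C(=O)OC
F8 | step 12 | methyl 3-[(1S,2R,6S)-2-(hydroxymethyl)-1,3-dimethyl-6-(prop-1-en-2-yl)cyclohex-3-en-1-yl]propanoate | OC[C@@H]1C(C)=CC[C@@H](C(C)=C)[C@]1(C)CCC(=O)OC
A1 | alternative 1 | 4-[(E)-3,3-diethoxyprop-1-enyl]-2,4-dimethoxy-3-(terpenyloxy)cyclobut-2-en-1-one, terpenyl = C3-silylated alcohol part of 19 | COC1=C(OC[C@@H]2C(C)=CC[C@H]3C(C)(C)[C@@H](O[Si](C)(C)C(C)(C)C)CC[C@]23C)C(OC)(/C=C/C(OCC)OCC)C1=O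
A2 | alternative 1 | 2-hydroxy-3,5-dimethoxy-4-(terpenyloxy)benzaldehyde diethyl acetal | Oc1c(OC)c(OC[C@@H]2C(C)=CC[C@H]3C(C)(C)[C@@H](O[Si](C)(C)C(C)(C)C)CC[C@]23C)c(OC)cc1C(OCC)OCC
A3 | alternative 2 | (2Z,6E)-10,11-epoxyfarnesyl ether of isofraxidin, (S)-epoxide | COc1cc2ccc(=O)oc2c(OC)c1OC/C=C(C)\CC/C=C(C)/CC[C@@H]1OC1(C)C
A4 | alternative 2 | 3-deacetyl target (identical with 21) | COc1cc2ccc(=O)oc2c(OC)c1OC[C@@H]1C(C)=CC[C@H]2C(C)(C)[C@@H](O)CC[C@]12C
A5 | alternative 3 | 2,6-dimethyl-1,4-benzoquinone | CC1=CC(=O)C=C(C)C1=O
A6 | alternative 3 | 4-methyl-3-(trimethylsilyloxy)penta-1,3-diene | C=CC(O[Si](C)(C)C)=C(C)C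
A7 | alternative 3 | cis-fused ene-dione adduct with C3 silyl enol ether | O=C1C(C)=CC(=O)[C@@H]2C(C)(C)C(O[Si](C)(C)C)=CC[C@]12C
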